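The numbers in the tables come from a simulation from invented constants; noise was put on by code.

A sound figure for conversion says nothing of how many chains share the reacted monomer, so a chain length can go far astray beside a good conversion.

Minutes of the meeting on the flask below.

| flask | free monomer | initiator | remark | time |
|---|---|---|---|---|
| south-west | 0.14 M | 2 mM | run made earlier |  |
| north | 0.22 M | 2 mM | run made earlier |  |
| south | 0.10 M | 1 mM | run made earlier |  |
| flask | 0.10 M | 2.0 mM |  | 80 min |

| run | time / min | monomer in chains / % | free monomer / % |
|---|---|---|---|
| south-west | 5.00 | 1 | 97 |
| south-west | 12.0 | 2 | 98 |
| south-west | 30.0 | 9 | 91 |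
| south-west | 60.0 | 16 | 84 |
| north | 15.0 | 7 | 95 |
| north | 30.0 | 12 | 91 |
| north | 50.0 | 18 | 85 |
| north | 60.0 | 19 | 79 |
| south | 5.00 | 0 | 101 |
| south | 12.0 | 2 | 98 |
| south | 30.0 | 4 | 95 |
| south | 60.0 | 11 | 90 |

(scatter of a reading: 1.5 percentage points)

- the average divides the monomer in chains by the number of chains begun, living and dead together
- the earlier runs were read with a standard deviation of 1.5 percentage points
- the earlier runs do not show the number of chains; that part of a forecast is a guess

1. average number of monomer units in a chain (chains begun, living or dead) at 80 min
2. part of the free monomer that has reacted at 80 min

The forecaster put the reacted part at 18 % (15 % to 21 %) and the average chain at 150 units (40 to 500), the latter “assuming typical initiator decomposition”, and called it very uncertain.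

I, taking the minutes, accepted that conversion but argued for another count of chains. The runs do not show chains, so any count is a guess, and mine was that each initiator begins one chain and that none stays unused by the asked time. The average then follows from the charge ratio, 50.0 here, which is the free monomer charged divided by the initiator charged, usually called the target degree of polymerisation. Multiplied by the reacted part, it gives the average chain. In powers of ten that multiplication is an addition: 1.70 plus −0.745 makes 0.954, an average of 9.00 units. This is well below the forecast's figure, and the meeting kept both.

The simulation gives an average of 7.91 units with 15.8 % reacted, so the forecast's average stands 19.0 times above it, while its reacted part lies inside its range. At 80.0 min this flask holds 0.071 % of its charged initiator. The charge ratio now adds 1.70 and −0.801 to make 0.898, which is 7.91 units.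

    free monomer + initiator → living end + monomer in chains (k = 0.0166 M⁻¹ s⁻¹)
    free monomer + living end → monomer in chains + living end, rate k2*[living end]*[free monomer] (k = 0.0584 M⁻¹ s⁻¹)
    monomer in chains + living end → free monomer + living end, rate k3*[living end] as long as [monomer in chains] is above zero (k = 0.00291 s⁻¹)
    2 living end → dead end (k = 0.0722 M⁻¹ s⁻¹)

The neighbour flask with 5.00 mM of initiator has a charge ratio of 20.0, and with 26.0 % reacted, 1.30 and −0.585 add to 0.716, which is 5.20 units. The computed average in that neighbour flask is 5.21 units.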